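I decide to rank these flasks by one number, the age of the target at the end, and not by amounts.

| flask | substrate | partner | reagent | temperature | time | remark |
|---|---|---|---|---|---|---|
| green | 26 mM | 31.2 mM | 104 mM (fed, over 3.0 min) | 60 °C | 20 min | all else is in the flask from the start; the feed brings no volume worth counting |
| blue | 26 mM (fed, over 12 min) | 31.2 mM | 104 mM |  | 20 min | the addition at 20 °C, then warmed to 60 °C; the feed brings no volume worth counting |
| violet | 26 mM | 31.2 mM | 104 mM (fed, over 12 min) | 60 °C | 20 min | all else is in the flask from the start; the feed brings no volume worth counting |
| red | 26 mM | 31.2 mM | 104 mM | 60 °C | 20 min | everything together at the start |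

    substrate + reagent → open intermediate (k1 = 0.24 M⁻¹ min⁻¹, Ea1 = 75.0 kJ mol⁻¹)
    target → over-reaction product (k2 = 0.054 min⁻¹, Ea2 = 89.0 kJ mol⁻¹)
    open intermediate → decomposed reagent (k3 = 0.16 min⁻¹, Ea3 = 87.0 kJ mol⁻¹)
    reagent + partner → second intermediate (k4 = 0.63 M⁻¹ min⁻¹, Ea4 = 52.0 kJ mol⁻¹)
    open intermediate + second intermediate → target (k5 = 2.7 M⁻¹ min⁻¹, Ea5 = 66.0 kJ mol⁻¹)
    (constants at 60 °C)

- the list of constants is for 60 °C, to be carried to other temperatures by the activation energies

* the best flask by share of target in target plus over-reaction product; "all alike" if 1.5 percentage points covers them all (green / blue / violet / red / all alike)
* share of target in target plus over-reaction product at the end, green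
* share of target in target plus over-reaction product at the end, blue
* share of target in target plus over-reaction product at the end, violet
* share of target in target plus over-reaction product at the end, red

1. Target forms at its constant times [open intermediate][second intermediate] and is lost at 0.054 min⁻¹. In red, open intermediate has a half-life of 4.3 min by its decay alone, shorter than the run, so I let [open intermediate] level off early. In red I also let [second intermediate] rise with a bend, because partner has a half-life of 10.6 min by step 4 with reagent held at its charge. The lag and the bend pull opposite ways, so I take the rate as growing in proportion to elapsed time. Such a rate gives target a mean age of a third of the window in which it forms.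

2. For red this gives 0.360. That product of loss constant and mean age is the age number. I take the natural logarithm of the share as minus this number, so red gets 69.8%. I let the charges drop out of the age of the target.

3. For a feed at 60 °C I shorten the window by half the feeding time, the mean delay of the reagent. I assume the addition at 20 °C is dead time.

- Green: 0.333, share 71.7%.
- Violet: 0.252, share 77.7%.
- Blue: 0.144, share 86.6%.

4. Blue has the lowest number, so I put it first. Is one number enough? Blue's window is about twice the half-life of open intermediate by its decay alone, so I expect blue's rate to rise more steeply and blue's share to lie a little higher. In my reckoning blue and red stand 17 percentage points apart against a margin of 1.5 points, so I do not call the flasks all alike. Green and red stand 1.9 points apart, and that is the weak place in my order.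

5. The forecast names blue, with green 71%, blue 88%, violet 78% and red 70%, holding that the share “depends almost entirely on how late in the 20 min the target forms”.

6. The simulation gives blue as best, with green 71.3%, blue 87.5%, violet 78.2% and red 68.9%. In blue at 20.0 min, open intermediate decays at 0.16 min⁻¹ and joins second intermediate at 0.0340 min⁻¹, which is 4.71 times slower. Blue then holds decomposed reagent at 7.39% of the substrate charged, against target at 0.983% and over-reaction product at 0.141%.

7. The same blue flask read at 50 min has a window of 38.0 min, so I reckon its age number at 0.684 and its share at 50.5%. The computed share is 44.1%.

The rate constants come from no measurement; the rest is arithmetic.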